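**Remarks on the chemistry (assumptions)**
- The (5R) acetal epimer of 7 is taken to be the one that crystallises. If the (5S) epimer crystallises instead, (+)-menthol is used, because only the acetal centre steers the cycloaddition and the auxiliary is lost in step 12.
- Centres that are erased later are carried as mixtures and left undefined in the SMILES: C1 in 10–12, sulfur in 12, C7 in 15–29, C10 in 17, C8 in 20.

## Analysis of the target

Compound 30 is a daucane-type hydroazulene: a cycloheptenone (ring A) fused along C4–C5 to a cyclopentane (ring B), with a 4-hydroxybenzoate on the C3 oxygen. The locants used throughout are: C1 (alkene carbon bearing CH3), C2 (alkene CH), C3 (ester carbinol), C4 (fusion CH), C5 (quaternary fusion carbon bearing CH3), C6 (CH2), C7 (ketone), C8 (CHOH), C9 (CH2), C10 (isopropyl carbinol). Ring A is C1–C7; ring B is C4, C5, C8, C9, C10. The five stereocentres C3, C4, C5, C8 and C10 are contiguous around the fusion. The rings are trans-fused (H4 anti to the C5 methyl), the C8 and C10 hydroxyls are both syn to the C5 methyl (so the isopropyl group is syn to H4), and the C3 oxygen is syn to H4. Sensitive features are the C3 ester (allylic and γ to the C7 ketone), the tertiary C10 alcohol, the free phenol, and, during assembly, any C10 carbonyl, which has the C3 oxygen in its β-position. The difficulty lies in the quaternary C5 flanked by three stereocentres, the trans fusion, and five oxygen functions at different oxidation levels. The strategy rests on one feature: C7=O, C1=C2 and C3–O are the carbonyl, alkene and bridgehead C–O of an 8-oxabicyclo[3.2.1]oct-3-en-2-one. Its second bridgehead bond, C6–O, lies α to the ketone and can be removed reductively, and its two-carbon bridge is C4–C5.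

## Retrosynthetic reasoning

**Ester and late redox (30 back to 23 and 26).** The C3 O–acyl bond is cut first, because an aryl ester β to a C10 carbonyl would not survive organometallic or enolate chemistry. In the forward sense 23 is esterified with silyl-protected acid 26 (from 24) to give 27 while C8 is still a ketone, so C3–OH is the only acylable hydroxyl. The C8 carbonyl is then reduced (28). C7 is carried as a silyl-protected allylic alcohol, so only one carbonyl is present at that reduction. Desilylation (29) and an oxidation selective for the allylic C7 alcohol finish the enone of 30.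

**Ring B, C9–C10 (22 back to 21).** Cutting C9–C10 gives a methyl ketone on the quaternary C5, which can enolise on one side only, and an isobutyryl group on C4. The forward aldol is a five-membered closure that has to set C10. The isopropyl group should take the face syn to H4, away from the ring A carbon C3.

**C8–C9, C10–isopropyl and the C4 centre (21 back to 16).** C8 and C10 are the acetal and carbonyl carbons of the lactone acetal in 16, a masked 1,4-keto aldehyde. An isopropyl nucleophile converts the lactone carbonyl into the C10 ketone and releases the C8 aldehyde and menthol 6 (18). C4 is inverted at this stage (19), for three reasons: it is α to the new ketone, no aldol partner exists yet, and the C5 formyl group cannot enolise. A methyl nucleophile and an oxidation then give 20 and 21.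

**Ring A adjustments and the C6–O bond (16 back to 9).** The oxygen bridge must be cut before ring B is made, for two reasons. A trans-fused five-membered ring cannot sit on the two-carbon bridge of the bicycle. A C4 enolate in the bicycle would also expel the bridging oxygen from C3. In enone 9 the bridging oxygen is α to the carbonyl through C6 but also vinylogously γ through C3. Electron transfer to an enone builds charge at C2, which would break C3–O, the wrong bond. The C1=C2 bond is therefore saturated temporarily by thiol addition (10), the α C6–O bond is cleaved reductively (11), and sulfoxide elimination (via 12) returns enone 13. C3–OH is silylated (14) so that it neither forms a lactol with the later C8 aldehyde nor is oxidised. C7 is reduced (15) and protected with a second, more robust silyl group (16) so that it is neither electrophilic nor enolisable in the following steps.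

**Key disconnection, C3–C4 and C5–C6 (9 back to 8 and 7).** Both bonds are formed at once by adding ylide 8 across the alkene of butenolide 7. This closes ring A, sets C3 and C5, places the C7 ketone, the C1=C2 alkene and the C3 oxygen at their final positions, and delivers C8 and C10 as differentiated carbonyl equivalents. Three selectivities are required. The methyl-bearing β-carbon must bond to the ylide terminus next to the oxido carbon. Attack must be anti to the menthyloxy group. Approach must be exo. C5 depends only on the face attacked; C3 depends on exo approach. C4 emerges cis and is corrected later.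

**Starting materials.** Ylide 8 comes from acetate 4, made from furoate 1 by reduction (2), Achmatowicz rearrangement (3) and acetylation. Butenolide 7 is the menthyl acetal of 5 with 6.

## Alternatives that were turned down

**Alternative 1: nitrile oxide cycloaddition.**
- Disconnection: ring A at C1–C7, with an O–CH2 bond that masks the future C1 methyl.
- Forward key step: oxidation of oxime A1 triggers an intramolecular nitrile oxide–alkene cycloaddition to isoxazoline A2. N–O cleavage, dehydration and alkene isomerisation would follow.
- For: ring B with C4, C5, C8 and C10 is complete on a cyclopentane before ring closure, so no late C4 inversion is needed. The C7 carbonyl is masked as C=N throughout. On ring B stereocontrol this plan is stronger than the chosen one.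
- Against: closing a seven-membered ring this way is entropically less favourable than the usual five- and six-membered cases. A1 is a pentasubstituted cyclopentane with two differentiated arms and an acyclic C3 centre, which means a long linear build. After the key step the enone still requires N–O reduction, dehydration and an exo-to-endo alkene shift next to an allylic oxygen.
- Comparison: the chosen route makes ring A, the C3 oxygen and quaternary C5 in one intermolecular step from two fragments of three and one steps, with enone and C3–O already at their final oxidation levels.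

**Alternative 2: vinylcarbenoid cyclopropanation and Cope rearrangement.**
- Disconnection: C1–C2 and C5–C6.
- Forward key step: a dirhodium carbenoid from diazo ester A3 cyclopropanates the ethoxyvinyl group of diene A4, and a divinylcyclopropane Cope rearrangement gives cycloheptadiene A5.
- For: it is convergent and catalytic, forms quaternary C5, and places oxygen at C7 and C3. On catalytic enantiocontrol it is stronger than an auxiliary approach.
- Against: the Cope step must create C5 from a tetrasubstituted ring alkene on a chiral diene, whose C8 and C10 groups may match or mismatch the catalyst. In A5 both C3 and C4 are sp2, so the C3 carbinol and the trans fusion are still unset. The C1 ester must be converted into a methyl group. A4 needs a multi-step stereocontrolled cyclopentene synthesis.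
- Comparison: the chosen cycloaddition sets C3 and C5 directly, leaves only C4 to correct, and its chiral partner 7 is one step from commercial materials.

**Alternative 3: semipinacol ring expansion.**
- Disconnection: the C4–C5 fusion bond.
- Forward key step: acid protonates the alkenyl group of cyclobutanol A6 at C6, and C4 migrates from C8 to the C5 cation, giving cyclopentanone A7.
- For: the quaternary centre and the C4–C5 bond are formed with retention at C4, and the C8 ketone is left for later reduction. On the fusion relationship this is stronger than the chosen route, which needs an epimerisation.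
- Against: the C5 configuration depends on the face of a planar cation, controlled only by conformation. Acid meets a tertiary and a propargylic silyl ether. A6 is laborious. Ring A is left entirely open, so C1–C7 closure and enone installation remain.
- Comparison: weaker in step economy, since the chosen route closes the seven-membered ring in its key step.

Key step: step 5

## Route

Step 1
Reactants: 1 methyl 3-methylfuran-2-carboxylate
Product: 2 (3-methylfuran-2-yl)methanol
Conditions: LiAlH4, Et2O, 0 °C
Reagents that add atoms: none
Why: Hydride reduction of the ester to the primary alcohol; the furan ring is inert to LiAlH4.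

Step 2
Reactants: 2 (3-methylfuran-2-yl)methanol
Product: 3 6-hydroxy-4-methyl-2H-pyran-3(6H)-one
Conditions: NBS, NaHCO3, NaOAc, THF/H2O (4:1), 0 °C
Reagents that add atoms: water, O
Why: Achmatowicz rearrangement: oxidative opening of the furan to the ene-dione and closure of the hydroxymethyl oxygen onto the aldehyde; the furan 3-methyl becomes the C4 methyl of the pyranone.

Step 3
Reactants: 3 6-hydroxy-4-methyl-2H-pyran-3(6H)-one
Product: 4 6-acetoxy-4-methyl-2H-pyran-3(6H)-one (racemic)
Conditions: Ac2O, pyridine, DMAP (cat.), CH2Cl2, 0 °C
Reagents that add atoms: acetic anhydride, CC(=O)OC(C)=O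
Why: Acetylation of the anomeric hydroxyl installs the leaving group for ylide formation; the stereocentre is irrelevant because it is lost in 8.

Step 4
Reactants: 5 5-hydroxy-4-methylfuran-2(5H)-one; 6 (−)-menthol
Product: 7 (5R)-5-[(1R,2S,5R)-menthyloxy]-4-methylfuran-2(5H)-one
Conditions: camphorsulfonic acid (cat.), toluene, reflux, Dean–Stark; crystallisation from petroleum ether, mother liquor re-equilibrated with acid and recycled
Reagents that add atoms: none
Why: Acid-catalysed acetalisation of the pseudo-acid; the two acetal epimers interconvert under acid, so crystallisation should funnel the material into one epimer (crystallisation-induced epimerisation).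

Step 5
Reactants: 4 6-acetoxy-4-methyl-2H-pyran-3(6H)-one; 7 (5R)-5-menthyloxy-4-methylfuran-2(5H)-one
Product: 9 exo oxa-bridged cycloadduct (8-oxabicyclo[3.2.1]oct-3-en-2-one fused at C4–C5 to the menthyloxy lactone), via 4-methyl-3-oxidopyrylium ylide 8 (not isolated)
Conditions: 7 (1 equiv), iPr2NEt, MeCN, 60 °C; 4 (3 equiv) added slowly by syringe pump
Reagents that add atoms: none
Why: The amine removes the proton α to the ketone of 4 and acetate leaves, giving ylide 8, whose two carbons flanking the ring oxygen add suprafacially to the butenolide alkene of 7 in a concerted, asynchronous (5+2) dipolar cycloaddition; the closest known reaction type is the intermolecular cycloaddition of 3-oxidopyrylium ylides with acrylates, enones and maleimides. Ring A is closed intermolecularly as a seven-membered carbocycle spanned by the former ring oxygen, by forming C3–C4 and C5–C6 in one step. Regiochemistry follows the polarisation of both partners: the ylide carbon next to the oxido carbon is the nucleophilic terminus and bonds to the electrophilic β-carbon C5, which places quaternary C5 next to C6 and the lactone carbonyl C10 on C4. C5 and C4 are set by attack on the face of 7 anti to the menthyloxy group of the (5R) acetal carbon, and are necessarily cis. C3 and C6 are set by exo approach, with the lactone on the side of the ylide oxygen and the C5 methyl under the enone; this is the one selectivity not enforced by a substrate element. Slow addition of 4 keeps the concentration of 8 low, so second-order self-dimerisation is disfavoured relative to capture by the sluggish trisubstituted alkene.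

Step 6
Reactants: 9 exo cycloadduct
Product: 10 C2 phenylthio adduct (saturated C7 ketone, C2–SPh syn to the oxygen bridge)
Conditions: PhSH, Et3N (0.1 equiv), CH2Cl2, 0 °C
Reagents that add atoms: thiophenol, Sc1ccccc1
Why: Thia-Michael addition to the strained enone from the face of the oxygen bridge; it removes the vinylogous link between the carbonyl and the C3–O bond, so that only the C6–O bond remains activated.

Step 7
Reactants: 10 C2 phenylthio adduct
Product: 11 ring-opened hydroxy ketone sulfide (C3–OH free, C6 now CH2)
Conditions: SmI2 (2.2 equiv), THF/MeOH, −78 °C; aq. NH4Cl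
Reagents that add atoms: none
Why: Reductive cleavage of an α-alkoxy ketone by SmI2: the ketyl expels the C6 oxygen as the C3 alkoxide and the samarium enolate is protonated by methanol; the lactone and the sulfide should be inert at −78 °C, and C3 keeps its configuration.

Step 8
Reactants: 11 hydroxy ketone sulfide
Product: 13 γ-hydroxy enone lactone acetal (C3–OH, C1=C2, C7=O), via sulfoxide 12 (not isolated)
Conditions: mCPBA (1.0 equiv), CH2Cl2, −78 °C; then Et3N, −78 °C to rt
Reagents that add atoms: none
Why: Sulfide oxidation followed by E1cB loss of benzenesulfenate through the C7 enolate regenerates the conjugated C1=C2 enone under mild conditions.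

Step 9
Reactants: 13 γ-hydroxy enone
Product: 14 C3 triethylsilyl ether
Conditions: Et3SiCl, imidazole, DMF, 0 °C to rt
Reagents that add atoms: chlorotriethylsilane, CC[Si](Cl)(CC)CC
Why: Silylation of the only hydroxyl; it prevents later lactol formation with the C8 aldehyde and oxidation at C3, and is removable in the presence of the second silyl group.

Step 10
Reactants: 14 C3 triethylsilyl ether
Product: 15 C7 allylic alcohol (C7 epimers)
Conditions: NaBH4, CeCl3·7H2O, MeOH, −78 °C
Reagents that add atoms: none
Why: Luche 1,2-reduction of the enone; the lactone acetal is not reduced at this temperature, and the C7 configuration is irrelevant because the centre is reoxidised in step 22.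

Step 11
Reactants: 15 C7 allylic alcohol
Product: 16 C7 tert-butyldimethylsilyl ether
Conditions: tBuMe2SiCl, imidazole, DMF, rt
Reagents that add atoms: tert-butylchlorodimethylsilane, CC(C)(C)[Si](C)(C)Cl
Why: Silylation removes the last acidic and electrophilic site of ring A before the organometallic and enolate steps.

Step 12
Reactants: 16 bis-silyl lactone acetal
Product: 18 cis keto aldehyde (C10 isobutyryl on C4 and C8 formyl on C5 on the same face), via cyclic hemiketal 17 (not isolated)
Conditions: iPrMgCl, CeCl3, THF, −78 °C; AcOH at −78 °C, then aq. NH4Cl, rt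
Reagents that add atoms: isopropylmagnesium chloride, CC(C)[Mg]Cl
Why: Mono-addition of a weakly basic organocerium reagent to the lactone carbonyl gives a tetrahedral alkoxide that persists at −78 °C; on work-up hemiketal 17 opens to the C10 ketone, and the resulting menthyl hemiacetal at C8 collapses to the aldehyde with loss of menthol. The hindered isopropyl ketone should resist a second addition.

Step 13
Reactants: 18 cis keto aldehyde
Product: 19 trans keto aldehyde (C4 epimer of 18)
Conditions: K2CO3, MeOH, 0 °C to rt
Reagents that add atoms: none
Why: Thermodynamic epimerisation through the C10 enolate: in 19 the C3 silyloxy, C4 acyl and C5 formyl groups alternate trans and can all be pseudo-equatorial. The C8 aldehyde cannot enolise, and an aldol from the isopropyl-side enolate would be a Baldwin-disfavoured 5-(enolendo)-exo-trig closure. Reversible enolisation in a protic medium should outrun loss of the β-silyloxy group.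

Step 14
Reactants: 19 trans keto aldehyde
Product: 20 C8 methyl carbinol (C8 epimers, in equilibrium with the cyclic hemiketal to C10)
Conditions: MeTi(OiPr)3 (from MeLi and ClTi(OiPr)3), THF, −40 to 0 °C
Reagents that add atoms: methyltitanium triisopropoxide, C[Ti](OC(C)C)(OC(C)C)OC(C)C
Why: The non-basic methyltitanium reagent adds to the aldehyde chemoselectively over the hindered ketone and does not enolise C4, so the configuration set in step 13 is retained.

Step 15
Reactants: 20 C8 methyl carbinol
Product: 21 trans 1,4-diketone (C8 acetyl on C5, C10 isobutyryl on C4)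
Conditions: Dess–Martin periodinane, NaHCO3, CH2Cl2, rt
Reagents that add atoms: none
Why: Buffered, non-basic oxidation of the secondary alcohol through its open-chain form; both C8 epimers converge.

Step 16
Reactants: 21 trans 1,4-diketone
Product: 22 trans-fused aldol (ring B closed, C8 ketone, C10 tertiary alcohol syn to the C5 methyl)
Conditions: LiN(SiMe3)2, THF, −78 to −40 °C; AcOH at −78 °C
Reagents that add atoms: none
Why: Intramolecular aldol addition (5-enolexo-exo-trig): the acetyl group can enolise only toward C9, and the enolate adds to the C10 ketone to close ring B trans-fused. C10 is set by placing the isopropyl group on the face of H4, away from the ring A carbon C3 and the C5 methyl. A cold quench avoids retro-aldol and dehydration.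

Step 17
Reactants: 22 trans-fused aldol
Product: 23 C3 alcohol
Conditions: PPTS, MeOH, 0 °C to rt
Reagents that add atoms: none
Why: Mild acidic methanolysis removes the triethylsilyl ether and leaves the secondary tert-butyldimethylsilyl ether, using the usual lability difference between the two groups.

Step 18
Reactants: 24 4-hydroxybenzoic acid
Product: 26 4-(triisopropylsilyloxy)benzoic acid, via silyl ester 25 (not isolated)
Conditions: iPr3SiCl (2.2 equiv), imidazole, DMF, rt; then AcOH, THF/H2O, rt
Reagents that add atoms: chlorotriisopropylsilane, CC(C)[Si](Cl)(C(C)C)C(C)C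
Why: Bis-silylation followed by selective hydrolysis of the labile silyl ester; the aryl silyl ether is stable to dilute acid.

Step 19
Reactants: 23 C3 alcohol; 26 4-(triisopropylsilyloxy)benzoic acid
Product: 27 C3 4-(triisopropylsilyloxy)benzoate
Conditions: EDC·HCl, DMAP, CH2Cl2, rt
Reagents that add atoms: none
Why: Steglich esterification with retention at C3; the tertiary C10 alcohol is not acylated, and with C10 now a carbinol the ester has no β-carbonyl through which to eliminate.

Step 20
Reactants: 27 C3 benzoate
Product: 28 C8 alcohol (C8–OH syn to the C5 methyl and to C10–OH)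
Conditions: NaBH4, MeOH, −20 °C
Reagents that add atoms: none
Why: Ketone reduction with hydride delivered anti to the pseudo-axial angular methyl on C5, the selectivity known for cyclopentanones next to a quaternary fusion carbon (17-keto steroids); the ester is not reduced.

Step 21
Reactants: 28 C8 alcohol
Product: 29 C7 allylic alcohol with free phenol
Conditions: Bu4NF, AcOH, THF, 0 °C to rt
Reagents that add atoms: none
Why: Buffered fluoride cleaves both the aryl triisopropylsilyl ether and the allylic tert-butyldimethylsilyl ether.

Step 22
Reactants: 29 C7 allylic alcohol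
Product: 30 target
Conditions: MnO2, CH2Cl2, rt
Reagents that add atoms: none
Why: MnO2 oxidises only the allylic C7 alcohol; the saturated C8 alcohol, the tertiary C10 alcohol and the electron-poor phenol should be untouched.

## Compound list

1 | methyl 3-methylfuran-2-carboxylate | COC(=O)c1occc1C | starting material
2 | (3-methylfuran-2-yl)methanol | Cc1ccoc1CO | intermediate
3 | 6-hydroxy-4-methyl-2H-pyran-3(6H)-one (racemic hemiacetal) | CC1=CC(O)OCC1=O | intermediate
4 | 6-acetoxy-4-methyl-2H-pyran-3(6H)-one (racemic) | CC1=CC(OC(C)=O)OCC1=O | intermediate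
5 | 5-hydroxy-4-methylfuran-2(5H)-one | CC1=CC(=O)OC1O | starting material
6 | (−)-menthol | CC(C)[C@@H]1CC[C@@H](C)C[C@H]1O | starting material
7 | (5R)-5-[(1R,2S,5R)-menthyloxy]-4-methylfuran-2(5H)-one | CC1=CC(=O)O[C@H]1O[C@@H]2C[C@H](C)CC[C@H]2C(C)C | intermediate
8 | 4-methyl-3-oxidopyrylium ylide (4-methylpyrylium-3-olate) | Cc1cc[o+]cc1[O-] | intermediate
9 | exo (5+2) adduct: 8-oxabicyclo[3.2.1]oct-3-en-2-one (C7=O, C1(CH3)=C2, oxygen bridge C3–O–C6) with the lactone acetal fused at C4–C5 syn to the bridge (C10 lactone C=O on C4, C8 menthyloxy acetal on C5; H4 and C5–CH3 endo) | CC1=C[C@@H]2O[C@H](C1=O)[C@@]3(C)[C@H](O[C@@H]4C[C@H](C)CC[C@H]4C(C)C)OC(=O)[C@H]32 | intermediate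
10 | C2 phenylthio adduct of 9 (C2–SPh syn to the oxygen bridge, C1 H/CH3 undefined) | CC1[C@H](Sc2ccccc2)[C@@H]3O[C@H](C1=O)[C@@]4(C)[C@H](O[C@@H]5C[C@H](C)CC[C@H]5C(C)C)OC(=O)[C@H]43 | intermediate
11 | cycloheptanone with C3–OH, C2–SPh, C6 H2 and the cis-fused menthyloxy lactone at C4–C5 | CC1[C@H](Sc2ccccc2)[C@H](O)[C@H]3[C@@](C)(CC1=O)[C@H](O[C@@H]4C[C@H](C)CC[C@H]4C(C)C)OC3=O | intermediate
12 | sulfoxide of 11 | CC1[C@H](S(=O)c2ccccc2)[C@H](O)[C@H]3[C@@](C)(CC1=O)[C@H](O[C@@H]4C[C@H](C)CC[C@H]4C(C)C)OC3=O | intermediate
13 | γ-hydroxy enone: cyclohept-2-enone (C7=O, C1(CH3)=C2, C3–OH) with cis-fused menthyloxy lactone at C4–C5 | CC1=C[C@H](O)[C@H]2[C@@](C)(CC1=O)[C@H](O[C@@H]3C[C@H](C)CC[C@H]3C(C)C)OC2=O | intermediate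
14 | C3 triethylsilyl ether of 13 | CC1=C[C@H](O[Si](CC)(CC)CC)[C@H]2[C@@](C)(CC1=O)[C@H](O[C@@H]3C[C@H](C)CC[C@H]3C(C)C)OC2=O | intermediate
15 | C7 allylic alcohol of 14 (C7 epimers) | CC1=C[C@H](O[Si](CC)(CC)CC)[C@H]2[C@@](C)(CC1O)[C@H](O[C@@H]3C[C@H](C)CC[C@H]3C(C)C)OC2=O | intermediate
16 | C7 tert-butyldimethylsilyl ether of 15 | CC1=C[C@H](O[Si](CC)(CC)CC)[C@H]2[C@@](C)(CC1O[Si](C)(C)C(C)(C)C)[C@H](O[C@@H]3C[C@H](C)CC[C@H]3C(C)C)OC2=O | intermediate
17 | cyclic hemiketal: isopropyl adduct at the lactone carbon C10 (C10 undefined) | CC1=C[C@H](O[Si](CC)(CC)CC)[C@H]2[C@@](C)(CC1O[Si](C)(C)C(C)(C)C)[C@H](O[C@@H]3C[C@H](C)CC[C@H]3C(C)C)OC2(O)C(C)C | intermediate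
18 | cis keto aldehyde: C4 isobutyryl and C5 formyl syn, C3–OSiEt3, C7–OSitBuMe2 | CC1=C[C@H](O[Si](CC)(CC)CC)[C@H](C(=O)C(C)C)[C@@](C)(CC1O[Si](C)(C)C(C)(C)C)C=O | intermediate
19 | trans keto aldehyde (C4 epimer of 18; isobutyryl anti to the formyl group and to C3–O) | CC1=C[C@H](O[Si](CC)(CC)CC)[C@@H](C(=O)C(C)C)[C@@](C)(CC1O[Si](C)(C)C(C)(C)C)C=O | intermediate
20 | C8 methyl carbinol from 19 (C8 epimers) | CC1=C[C@H](O[Si](CC)(CC)CC)[C@@H](C(=O)C(C)C)[C@@](C)(CC1O[Si](C)(C)C(C)(C)C)C(C)O | intermediate
21 | trans 1,4-diketone: C5 acetyl (C8, C9) and C4 isobutyryl (C10) | CC1=C[C@H](O[Si](CC)(CC)CC)[C@@H](C(=O)C(C)C)[C@@](C)(CC1O[Si](C)(C)C(C)(C)C)C(C)=O | intermediate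
22 | trans-fused hydroazulene aldol: C8 ketone, C10 tertiary OH syn to C5–CH3, isopropyl syn to H4, C3–OSiEt3, C7–OSitBuMe2 | CC1=C[C@H](O[Si](CC)(CC)CC)[C@@H]2[C@@](C)(CC1O[Si](C)(C)C(C)(C)C)C(=O)C[C@@]2(O)C(C)C | intermediate
23 | C3 alcohol of 22 | CC1=C[C@H](O)[C@@H]2[C@@](C)(CC1O[Si](C)(C)C(C)(C)C)C(=O)C[C@@]2(O)C(C)C | intermediate
24 | 4-hydroxybenzoic acid | OC(=O)c1ccc(O)cc1 | starting material
25 | triisopropylsilyl 4-(triisopropylsilyloxy)benzoate | CC(C)[Si](OC(=O)c1ccc(O[Si](C(C)C)(C(C)C)C(C)C)cc1)(C(C)C)C(C)C | intermediate
26 | 4-(triisopropylsilyloxy)benzoic acid | OC(=O)c1ccc(O[Si](C(C)C)(C(C)C)C(C)C)cc1 | intermediate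
27 | C3 4-(triisopropylsilyloxy)benzoate of 23 | CC1=C[C@H](OC(=O)c2ccc(O[Si](C(C)C)(C(C)C)C(C)C)cc2)[C@@H]3[C@@](C)(CC1O[Si](C)(C)C(C)(C)C)C(=O)C[C@@]3(O)C(C)C | intermediate
28 | C8 alcohol of 27 (C8–OH syn to C5–CH3) | CC1=C[C@H](OC(=O)c2ccc(O[Si](C(C)C)(C(C)C)C(C)C)cc2)[C@@H]3[C@@](C)(CC1O[Si](C)(C)C(C)(C)C)[C@H](O)C[C@@]3(O)C(C)C | intermediate
29 | C7 allylic alcohol with free phenol (C7 epimers) | CC1=C[C@H](OC(=O)c2ccc(O)cc2)[C@@H]3[C@@](C)(CC1O)[C@H](O)C[C@@]3(O)C(C)C | intermediate
30 | CNP0199397.1 | CC1=C[C@H](OC(=O)c2ccc(O)cc2)[C@@H]2[C@@](C)(CC1=O)[C@H](O)C[C@@]2(O)C(C)C | target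

## Step count and least certain steps

Total: 22 steps. Longest linear sequence: 20 steps (steps 1–3, 5–17, 19–22).

**Step 5 (key step).** The most likely failure is poor exo/endo discrimination, because the endo transition state gains from overlap of the lactone carbonyl with the ylide π system. Slow capture of 8 by the β-methyl butenolide, with self-dimerisation of 8, would aggravate the loss. Both adducts have the correct C5, since the face of 7 is chosen by the auxiliary; they differ only at C3 (C6 is erased). Fallback, setting out from 4 and 7 and returning at 13: the endo adduct F1 is taken through the conditions of steps 6–8, giving thiol adduct F2, hydroxy ketone F3 and, via sulfoxide F4, the C3-epimeric γ-hydroxy enone F5. F5 is inverted at C3 by Mitsunobu reaction with formic acid (PPh3, DIAD, THF, 0 °C) to formate F6. Mild methanolysis (KHCO3, MeOH/H2O, 0 °C) then gives 13. The inversion is placed this early because the C4 equilibrium of step 13 depends on the C3 substituent being on the face opposite to the C4 acyl group.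

**Step 13.** The equilibrium at C4 may not lie far enough on the trans side, because the formyl group on C5 is sterically small and differs little from the methyl group; loss of the β-silyloxy group from the enolate is the second concern. Fallback, setting out from 18 and returning at 21: 18 is carried without epimerisation through the conditions of steps 14 and 15 to cis carbinol F7 and cis diketone F8. F8 is equilibrated with NaOMe in MeOH at 0 °C. There the C5 substituent is the larger acetyl group, so the trans arrangement is favoured more strongly, and any cis-fused aldol can revert by retro-aldol. Material that closes directly to 22 is the product of step 16 in any case.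

**Step 16.** The lithium aldolate of a hindered tertiary carbinol may revert (retro-aldol) or dehydrate on warming, and the isopropyl ketone flanked by C4 is a poor acceptor, so conversion may stall. Fallback, setting out from 21 and returning at 22: kinetic silylation (LiN(iPr)2 with Me3SiCl present, THF, −78 °C) gives silyl enol ether F9. NBS (THF, 0 °C) gives bromomethyl ketone F10. SmI2 (THF, −78 °C) generates the samarium enolate regiospecifically for an intramolecular Reformatsky-type addition to C10, which is not reversible at low temperature.

**Step 20.** Partial hydride delivery from a borate bound to the C10 hydroxyl would bring hydride to the face syn to the angular methyl and give the C8 epimer. Fallback, setting out from 27 and returning at 29: the C10 hydroxyl is capped (Me3SiOTf, 2,6-lutidine, CH2Cl2, −78 °C) to give F11. Reduction with the bulky LiBH(sBu)3 (THF, −78 °C), which can only approach anti to the angular methyl and the C10 silyloxy group, gives F12. The conditions of step 21 remove all three silyl groups to give 29.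

## Further compounds

F1 | step 5 | endo (5+2) adduct (oxygen bridge anti to the lactone; C3 and C6 epimer of 9) | CC1=C[C@H]2O[C@@H](C1=O)[C@@]3(C)[C@H](O[C@@H]4C[C@H](C)CC[C@H]4C(C)C)OC(=O)[C@H]32
F2 | step 5 | C2 phenylthio adduct of F1 (C1 undefined) | CC1[C@@H](Sc2ccccc2)[C@H]3O[C@@H](C1=O)[C@@]4(C)[C@H](O[C@@H]5C[C@H](C)CC[C@H]5C(C)C)OC(=O)[C@H]43
F3 | step 5 | ring-opened hydroxy ketone sulfide, C2 and C3 epimer of 11 | CC1[C@@H](Sc2ccccc2)[C@@H](O)[C@H]3[C@@](C)(CC1=O)[C@H](O[C@@H]4C[C@H](C)CC[C@H]4C(C)C)OC3=O
F4 | step 5 | sulfoxide of F3 | CC1[C@@H](S(=O)c2ccccc2)[C@@H](O)[C@H]3[C@@](C)(CC1=O)[C@H](O[C@@H]4C[C@H](C)CC[C@H]4C(C)C)OC3=O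
F5 | step 5 | C3 epimer of γ-hydroxy enone 13 | CC1=C[C@@H](O)[C@H]2[C@@](C)(CC1=O)[C@H](O[C@@H]3C[C@H](C)CC[C@H]3C(C)C)OC2=O
F6 | step 5 | C3 formate of 13 (C3 inverted relative to F5) | CC1=C[C@H](OC=O)[C@H]2[C@@](C)(CC1=O)[C@H](O[C@@H]3C[C@H](C)CC[C@H]3C(C)C)OC2=O
F7 | step 13 | cis C8 methyl carbinol (C4 epimer of 20, C8 epimers) | CC1=C[C@H](O[Si](CC)(CC)CC)[C@H](C(=O)C(C)C)[C@@](C)(CC1O[Si](C)(C)C(C)(C)C)C(C)O
F8 | step 13 | cis 1,4-diketone (C4 epimer of 21) | CC1=C[C@H](O[Si](CC)(CC)CC)[C@H](C(=O)C(C)C)[C@@](C)(CC1O[Si](C)(C)C(C)(C)C)C(C)=O
F9 | step 16 | trimethylsilyl enol ether of the acetyl group of 21 (C8–OSiMe3, C8=C9) | CC1=C[C@H](O[Si](CC)(CC)CC)[C@@H](C(=O)C(C)C)[C@@](C)(CC1O[Si](C)(C)C(C)(C)C)C(=C)O[Si](C)(C)C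
F10 | step 16 | C9 bromo derivative of 21 (bromomethyl ketone) | CC1=C[C@H](O[Si](CC)(CC)CC)[C@@H](C(=O)C(C)C)[C@@](C)(CC1O[Si](C)(C)C(C)(C)C)C(=O)CBr
F11 | step 20 | C10 trimethylsilyl ether of 27 | CC1=C[C@H](OC(=O)c2ccc(O[Si](C(C)C)(C(C)C)C(C)C)cc2)[C@@H]3[C@@](C)(CC1O[Si](C)(C)C(C)(C)C)C(=O)C[C@@]3(O[Si](C)(C)C)C(C)C
F12 | step 20 | C8 alcohol from F11 (C8–OH syn to C5–CH3) | CC1=C[C@H](OC(=O)c2ccc(O[Si](C(C)C)(C(C)C)C(C)C)cc2)[C@@H]3[C@@](C)(CC1O[Si](C)(C)C(C)(C)C)[C@H](O)C[C@@]3(O[Si](C)(C)C)C(C)C
A1 | alternative 1 | ring B cyclopentane oxime: C6–C7 oxime arm on C5, C3(OPMB)–C2–C1 allyl arm on C4, C8–OSitBuMe2, C10–OSiEt3 (oxime geometry undefined) | ON=CC[C@@]1(C)[C@H](O[Si](C)(C)C(C)(C)C)C[C@@](O[Si](CC)(CC)CC)(C(C)C)[C@@H]1[C@@H](OCc2ccc(OC)cc2)CC=C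
A2 | alternative 1 | tricyclic isoxazoline (ring A closed, C7 as C=N, future C1 methyl as O–CH2) | C1ON=C2C[C@@]3(C)[C@H](O[Si](C)(C)C(C)(C)C)C[C@@](O[Si](CC)(CC)CC)(C(C)C)[C@@H]3[C@@H](OCc4ccc(OC)cc4)C[C@@H]12
A3 | alternative 2 | allyl 3-(tert-butyldimethylsilyloxy)-2-diazobut-3-enoate | C=CCOC(=O)C(=[N+]=[N-])C(=C)O[Si](C)(C)C(C)(C)C
A4 | alternative 2 | cyclopentenyl diene: 1-(1-ethoxyvinyl)-2-methylcyclopentene with C8–OSitBuMe2 and C10 (OSiEt3, isopropyl) | C=C(OCC)C1=C(C)[C@H](O[Si](C)(C)C(C)(C)C)C[C@@]1(O[Si](CC)(CC)CC)C(C)C
A5 | alternative 2 | bicyclic cycloheptadiene (C7 silyl enol ether of the β-keto ester, C3 ethyl enol ether) | C=CCOC(=O)C1=C(O[Si](C)(C)C(C)(C)C)C[C@@]2(C)[C@H](O[Si](C)(C)C(C)(C)C)C[C@@](O[Si](CC)(CC)CC)(C(C)C)C2=C(OCC)C1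
A6 | alternative 3 | alkenyl cyclobutanol (C8 carbinol carbon bearing the C5=C6 alkenyl group; C8 and alkene geometry undefined) | CC#C[C@H](O[Si](C)(C)C(C)(C)C)[C@@H]1C(O)(C(C)=CCOCc2ccccc2)C[C@@]1(O[Si](CC)(CC)CC)C(C)C
A7 | alternative 3 | α-quaternary cyclopentanone (ring B) with benzyloxyethyl and alkynyl carbinol chains trans | CC#C[C@H](O[Si](C)(C)C(C)(C)C)[C@@H]1[C@@](C)(CCOCc2ccccc2)C(=O)C[C@@]1(O[Si](CC)(CC)CC)C(C)C
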